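Abbreviations: TBS = tert-butyldimethylsilyl, TES = triethylsilyl, Ipc = isopinocampheyl, OTf = triflate. Atom labels: seven-membered ring C1 (carbinol carrying the crotonoyl group, ketone carbon CK), C2 (CHMe), C3 (CHOH), C4 (CH2), C5 (ring fusion), C6 (lactone oxygen), C7 (isobutyrate); lactone CHMe = C11, lactone C=O = C12. Compound numbers are those of the steps below.

## Analysis of the target

The target is a cis-fused bicycle: a cycloheptane (C1–C7) with a γ-lactone (O–C12–C11) across C5–C6. It has seven stereocentres, six on the carbocycle (C1 S, C2 S, C3 R, C5 S, C6 R, C7 S) and C11 (R) on the lactone; C1 is fully substituted and carries the tertiary hydroxyl and the (E)-crotonoyl group. The three lactone substituents (C11 methyl, the C5–C4 bond, the C6–C7 bond) are all cis. On the carbocycle C6–O/C7–O and C7–O/C1–O are trans, C1–OH/C2–Me are cis, and C2–Me/C3–OH are trans, which in the open chain is a syn methyl/hydroxyl pair. Sensitive groups are the tertiary α-ketol next to a β-acyloxy group (retro-aldol, acyl migration), the enone, the secondary isobutyrate, and the cis α-methyl lactone, whose C11 epimerises to the trans isomer under base. The hard parts are the quaternary C1 wedged between two stereocentres in a medium ring and the contra-thermodynamic all-cis lactone. The strategy rests on one feature: C1 is the only hydrogen-bearing carbon α to the crotonoyl ketone (the other side is vinylic) and C7 is a carbinol, so the C1–C7 bond is the bond of a ketone–aldehyde aldol. Forming it closes the seven-membered ring and creates C1 and C7 with the crotonoyl group already in place.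

## Retrosynthetic reasoning

32 back to 29 (C7–O acyl bond, two O–Si bonds). The isobutyrate is cut first because the ring-closing aldol frees exactly the C7 hydroxyl while C1–O and C3–O are still silylated. Acylation of 29 with isobutyryl chloride 30 to give 31 therefore needs no selectivity, and only a non-basic desilylation remains.

29 back to 26 (C1–C7). This is the key cut. It is made here because no other bond removes the quaternary centre, the ring and two stereocentres together while keeping the crotonoyl ketone at its final oxidation level. The forward reaction must enolise the α-silyloxy enone at C1 only and add the enolate to the C7 aldehyde with C1–O/C7–O trans. The C1 configuration of 26 is lost on enolisation, so it need not be controlled earlier.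

26 back to 21 and 22 (CK–vinyl bond, oxidation levels at CK and C7). The enone is taken apart into the α-silyloxy aldehyde 21 and (E)-1-bromoprop-1-ene 22; addition gives 23 and oxidation gives 24. The C7 aldehyde is unveiled last (24 to 25 to 26) because an α-alkoxy aldehyde on the all-cis lactone is the most epimerisable group of the sequence.

21 back to 17 (C1–O and CK–O). The vicinal oxygens come from dihydroxylation of a terminal alkene (18). One-pot differentiation (primary TES, secondary TBS, 20) allows direct oxidation of the TES ether to 21. The gain is that the C1 configuration can be left uncontrolled.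

17 back to 14 and 15 (C2–C3). The syn C2-methyl/C3-hydroxyl pair is a crotylboration retron. A Z-crotyl reagent from cis-2-butene 15 is required; an E-crotyl reagent would give the C2 epimer. The aldehyde stereocentres are remote, so a chiral borane must set the absolute sense.

14 back to 12 (two C–H bonds at C5 and C11). The all-cis lactone 13 cannot be made by conjugate addition, which places the new group trans to the C6 substituent. It is made instead by syn-hydrogenation of the tetrasubstituted butenolide 12 from the face opposite the silyloxymethyl group. Aldehyde 14 then follows by direct oxidation of the TES ether.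

12 back to 1 (C5–C4 bond, C11–methyl bond). The butenolide 12 comes from the saturated lactone 10 by selenoxide elimination. The methyl carbon comes from iodomethane 6 (5 to 7). The two-carbon arm comes from vinylmagnesium bromide 3 added to 2, followed by hydroboration (7 to 9) and silylation (10). The stereocentres made in these steps are erased again; only C6, from the chiral-pool butenolide 1, is carried through.

## Alternatives that were turned down

Alternative 1: Cut C5–C6 and the lactone C–O bond together. In the forward step CrCl2 turns the Z allylic bromide of the open-chain aldehyde A1 into an allylchromium species whose γ-carbon (C5) adds to the C6 aldehyde; the alkoxide then lactonises to give the cis-fused α-methylene lactone A2. In its favour: two rings, one C–C and one C–O bond and two stereocentres in a single, non-basic and well-precedented medium-ring closure. Against it for this target: C1 and C7 must be set beforehand in an acyclic chain. After closure the C11 methyl needs a hydrogenation that competes with the alkyne, and the ethynyl group must still be grown into the crotonoyl ketone. The acetonide has to be removed and C7 acylated selectively. In ring-closing precedent and in making the lactone at the same time it is stronger than the chosen route. The chosen route offers instead the quaternary C1 formed in the closure itself and an endgame of two steps instead of roughly six to eight.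

Alternative 2: Cut C3–C4. CrCl2 with catalytic NiCl2 converts the alkenyl iodide of A3 into an alkenylchromium nucleophile that adds to the C3 aldehyde, giving the bicyclic allylic alcohol A4. In its favour: the reaction tolerates the lactone and ester, needs no enolate, and the new C3 hydroxyl can direct hydrogenation of C4=C5 to the correct face. Against it: the C3 configuration depends on 1,2-induction inside a ring-closing transition state. The β,γ-unsaturated lactone in A3 and A4 has a doubly activated C11–H (epimerisation, migration into conjugation). The masked methyl ketone must later be extended to the enone by aldol condensation. Above all, the C1–C7 bond with its quaternary centre still has to be made acyclically, so the main problem is moved rather than solved. In closure reliability it is at least as strong as the chosen route. The chosen route offers the solution of C1 and a shorter endgame.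

Alternative 3: Cut C2–C3 by a type 2 carbonyl-ene reaction. Me2AlCl activates the C3 aldehyde of A5; C2 of the Z trisubstituted alkene attacks while a methyl hydrogen passes to oxygen, giving A6 with an exocyclic methylene on C1. In its favour: C2 and C3 are set in an ordered transition state, and no base comes near the cis lactone or the α-alkoxy centres; on this point it is stronger than the chosen route. Against it: the C7 isobutyrate of A5 is allylic and can ionise under the Lewis acid, and several Lewis-basic sites consume reagent. A6 also lacks the C1 oxygen and three of the four crotonoyl carbons. These need a face-selective dihydroxylation of a hindered exocyclic alkene, oxidation, propenyl addition and reoxidation next to a migration-prone ester (six or more steps, with C1 uncontrolled). The chosen route offers C1 and C7 formed together with the crotonoyl group in place.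

Key step: step 17

Remark: 1 is taken to be purchasable as the (R) enantiomer; its stereocentre becomes C6 unchanged.
Remark: step 10 is not stereocontrolled at C1, so 18–26 are pairs of C1 epimers (drawn and named as the 1R epimer) and 23 is also a pair of CK carbinol epimers; this is harmless because step 17 planarises C1 and step 14 oxidises CK.

## Steps

Step 1
Reactants: 1 (R)-5-(hydroxymethyl)furan-2(5H)-one
Product: 2 (R)-5-(TBSO-methyl)furan-2(5H)-one
Conditions: TBSCl, imidazole, CH2Cl2, 0 °C → rt
Reagents that add atoms: tert-butyldimethylsilyl chloride, CC(C)(C)[Si](C)(C)Cl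
Why: Standard silylation of the primary alcohol; the bulky silyloxymethyl group is the control element for face selectivity in steps 2 and 7.

Step 2
Reactants: 2; 3 vinylmagnesium bromide
Product: 5 (4S,5R)-5-(TBSO-methyl)-4-vinyldihydrofuran-2(3H)-one, via silyl ketene acetal 4 (not isolated)
Conditions: CH2=CHMgBr, CuBr·SMe2 (10 mol %), Me3SiCl, THF, −78 °C; aq NH4Cl
Reagents that add atoms: vinylmagnesium bromide, C=C[Mg]Br
Why: Copper-catalysed conjugate addition of the Grignard reagent, trapped as ketene acetal 4 and hydrolysed on work-up; the vinyl group enters anti to the C5 substituent. The new centre only delivers the two-carbon arm and is re-set in step 7.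

Step 3
Reactants: 5; 6 iodomethane
Product: 7 (3R,4R,5R)-5-(TBSO-methyl)-3-methyl-4-vinyldihydrofuran-2(3H)-one
Conditions: LiN(iPr)2, THF, −78 °C; MeI, DMPU, −78 → −40 °C
Reagents that add atoms: iodomethane, CI
Why: Kinetic lactone enolate alkylation trans to the vinyl group; it only brings in the C11 methyl carbon, since this centre is flattened in step 6 and re-set in step 7.

Step 4
Reactants: 7
Product: 9 (3R,4R,5R)-4-(2-hydroxyethyl)-5-(TBSO-methyl)-3-methyldihydrofuran-2(3H)-one, via B-alkyl-9-BBN adduct 8 (not isolated)
Conditions: 9-BBN, THF, 0 °C → rt; then 30% H2O2, aq NaOAc, 0 °C → rt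
Reagents that add atoms: hydrogen peroxide, OO
Why: Anti-Markovnikov hydroboration–oxidation of the terminal alkene; 9-BBN leaves the lactone alone and the acetate-buffered oxidation avoids ring opening.

Step 5
Reactants: 9
Product: 10 (3R,4R,5R)-5-(TBSO-methyl)-3-methyl-4-[2-(TESO)ethyl]dihydrofuran-2(3H)-one
Conditions: Et3SiCl, imidazole, CH2Cl2, 0 °C
Reagents that add atoms: chlorotriethylsilane, CC[Si](Cl)(CC)CC
Why: Silylation of the primary alcohol; a TES ether is chosen because it survives steps 6 and 7 and is oxidised directly in step 8 while the TBS ether stays.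

Step 6
Reactants: 10
Product: 12 (R)-5-(TBSO-methyl)-3-methyl-4-[2-(TESO)ethyl]furan-2(5H)-one, via α-phenylselanyl lactone 11 (not isolated)
Conditions: LiN(iPr)2, THF, −78 °C; PhSeBr; then 30% H2O2, pyridine, CH2Cl2, 0 °C → rt
Reagents that add atoms: none
Why: Selenenylation of the enolate occurs anti to the side chain, so selenium sits cis to the hydrogen on the neighbouring ring carbon; oxidation and syn-elimination of the selenoxide (Reich–Grieco dehydrogenation) should then give the ring-conjugated tetrasubstituted butenolide. Pyridine buffering protects the silyl ethers.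

Step 7
Reactants: 12
Product: 13 (3R,4S,5R)-5-(TBSO-methyl)-3-methyl-4-[2-(TESO)ethyl]dihydrofuran-2(3H)-one (all-cis)
Conditions: H2 (4 atm), 5% Rh/Al2O3, EtOAc, rt
Reagents that add atoms: none
Why: Heterogeneous syn-hydrogenation; both hydrogens are delivered to the face opposite the silyloxymethyl group, so the methyl group and the side chain end cis to it. This sets C5 and C11 relative to C6.

Step 8
Reactants: 13
Product: 14 2-[(2R,3S,4R)-2-(TBSO-methyl)-4-methyl-5-oxooxolan-3-yl]acetaldehyde
Conditions: (COCl)2, DMSO, CH2Cl2, −78 → −40 °C; Et3N, −78 → 0 °C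
Reagents that add atoms: none
Why: Swern conditions cleave and oxidise a primary TES ether in one operation, whereas TBS ethers are inert; no epimerisation of C11 is expected at these temperatures.

Step 9
Reactants: 14; 15 cis-2-butene
Product: 17 (3R,4S,5R)-5-(TBSO-methyl)-4-[(2R,3R)-2-hydroxy-3-methylpent-4-en-1-yl]-3-methyldihydrofuran-2(3H)-one, via diisopinocampheylborinate 16 (not isolated)
Conditions: cis-2-butene, KOtBu, n-BuLi, THF, −78 → −45 °C; (−)-Ipc2BOMe, −78 °C; BF3·OEt2; 14, −78 °C; then NaBO3·4H2O, THF/H2O, rt
Reagents that add atoms: cis-2-butene, C/C=C\C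
Why: Brown crotylboration; the Z-crotylborane reacts through a chair transition state to give the syn C2-methyl/C3-hydroxyl adduct, and the Ipc groups of the (+)-α-pinene series direct attack to the Si face of the aldehyde. This sets C3 as R, and C2 with it, by reagent control over the remote lactone centres; the perborate work-up spares the lactone.

Step 10
Reactants: 17
Product: 18 (3R,4S,5R)-5-(TBSO-methyl)-3-methyl-4-[(2R,3S,4R)-2,4,5-trihydroxy-3-methylpentyl]dihydrofuran-2(3H)-one
Conditions: OsO4 (2 mol %), NMO, acetone/H2O, rt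
Reagents that add atoms: N-methylmorpholine N-oxide, C[N+]1([O-])CCOCC1; water, O
Why: Upjohn dihydroxylation of the terminal alkene; face selectivity at C1 is low and not needed because C1 is planarised in step 17.

Step 11
Reactants: 18
Product: 20 (3R,4S,5R)-4-[(2R,3S,4R)-2,4-bis(TBSO)-3-methyl-5-(TESO)pentyl]-5-(TBSO-methyl)-3-methyldihydrofuran-2(3H)-one, via primary TES ether 19 (not isolated)
Conditions: Et3SiCl (1.05 equiv), 2,6-lutidine, DMAP (cat.), CH2Cl2, −78 → −40 °C; then TBSOTf (3 equiv), −40 → 0 °C
Reagents that add atoms: chlorotriethylsilane, CC[Si](Cl)(CC)CC; tert-butyldimethylsilyl triflate, CC(C)(C)[Si](C)(C)OS(=O)(=O)C(F)(F)F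
Why: The unhindered primary hydroxyl is silylated first at low temperature; the silyl triflate then caps both secondary hydroxyls in the same flask. C1–O and C3–O end as robust TBS ethers and the CK oxygen as the one group that step 12 oxidises.

Step 12
Reactants: 20
Product: 21 (2R,3S,4R)-2,4-bis(TBSO)-5-[(2R,3S,4R)-2-(TBSO-methyl)-4-methyl-5-oxooxolan-3-yl]-3-methylpentanal
Conditions: (COCl)2, DMSO, CH2Cl2, −78 → −40 °C; Et3N, −78 → 0 °C
Reagents that add atoms: none
Why: Direct Swern oxidation of the primary TES ether as in step 8; the three TBS ethers, the primary one at C7–O included, should remain.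

Step 13
Reactants: 21; 22 (E)-1-bromoprop-1-ene
Product: 23 (2E,5R,6S,7R)-5,7-bis(TBSO)-6-methyl-8-[(2R,3S,4R)-2-(TBSO-methyl)-4-methyl-5-oxooxolan-3-yl]oct-2-en-4-ol
Conditions: 22, t-BuLi (2 equiv), Et2O, −78 °C; CeCl3, THF, −78 °C; then 21, −78 °C
Reagents that add atoms: (E)-1-bromoprop-1-ene, C/C=C/Br
Why: Bromine–lithium exchange keeps the E geometry, and the organocerium reagent is non-basic and adds to the aldehyde only, leaving the lactone and C11 alone. The configuration of the new carbinol is irrelevant.

Step 14
Reactants: 23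
Product: 24 (2E,5R,6S,7R)-5,7-bis(TBSO)-6-methyl-8-[(2R,3S,4R)-2-(TBSO-methyl)-4-methyl-5-oxooxolan-3-yl]oct-2-en-4-one
Conditions: Dess–Martin periodinane, NaHCO3, CH2Cl2, 0 °C → rt
Reagents that add atoms: none
Why: Dess–Martin oxidation of the allylic alcohol to the E-enone under buffered, non-basic conditions.

Step 15
Reactants: 24
Product: 25 (2E,5R,6S,7R)-5,7-bis(TBSO)-8-[(2R,3S,4R)-2-(hydroxymethyl)-4-methyl-5-oxooxolan-3-yl]-6-methyloct-2-en-4-one
Conditions: HF·pyridine, pyridine, THF, 0 °C
Reagents that add atoms: none
Why: Buffered HF·pyridine cleaves primary TBS ethers much faster than hindered secondary ones, which should free only the C7 hydroxyl.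

Step 16
Reactants: 25
Product: 26 (2R,3S,4R)-3-[(2R,3S,4R,6E)-2,4-bis(TBSO)-3-methyl-5-oxooct-6-en-1-yl]-4-methyl-5-oxooxolane-2-carbaldehyde
Conditions: Dess–Martin periodinane, NaHCO3, CH2Cl2, 0 °C
Reagents that add atoms: none
Why: Dess–Martin oxidation to the α-alkoxy aldehyde without amine base, so that C6 on the all-cis lactone is not epimerised; the aldehyde is used at once.

Step 17
Reactants: 26
Product: 29 (3R,3aS,5R,6S,7S,8S,8aR)-7-[(E)-but-2-enoyl]-5,7-bis(TBSO)-8-hydroxy-3,6-dimethyloctahydro-2H-cyclohepta[b]furan-2-one, via boron dienolate 27 (not isolated), via boron aldolate 28 (not isolated)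
Conditions: Bu2BOTf, iPr2NEt, CH2Cl2 (0.005 M), −78 → 0 °C; then pH 7 buffer, MeOH, 30% H2O2, 0 °C
Reagents that add atoms: none
Why: Proposed new method: Bu2BOTf complexes the ketone and iPr2NEt removes its only α-hydrogen (at C1), which erases the C1 configuration of both epimers of 26 and gives the cross-conjugated boron dienolate 27; C1 then adds to the boron-activated C7 aldehyde through a six-membered boron-bridged chair to give aldolate 28, which the buffered peroxide work-up releases as 29. The closest known reaction type is the boron triflate/amine soft-enolisation aldol of α-oxygenated ketones and its intramolecular ketone–aldehyde version; what has not been shown is a fully substituted α-silyloxy enolate carbon combined with a seven-membered closure. The ring closes in a 7-(enolexo)-exo-trig mode, with the enolate C=C outside the new ring and the aldehyde C=O exo to it. The enolate is expected to form with the branched C2 substituent cis to O–B, as the α-alkyl group is in the Z enolborinates made under these conditions, and with the silyloxy group cis to the propenyl group, which also keeps the C1–O and C=O dipoles opposed during deprotonation. C1 is controlled by the C2 stereocentre: 1,3-allylic strain holds C2–H in the enolate plane, the tether reaches the enolate from the face opposite the C2 methyl group, and the silyloxy group therefore ends cis to that methyl. C7 is controlled by the chair: with C2 pseudoaxial on the enolate carbon the aldehyde must place C6 pseudoequatorial, which makes C1–O and C7–O trans and gives the required trans C6–O/C7–O (anti-Felkin) sense, the sense such enolates usually favour because the Felkin arrangement suffers a syn-pentane contact. The step needs chemoselective enolisation of the ketone (lactones are not enolised by this reagent pair, and the intramolecular aldol should trap 27 before the aldehyde α-carbon C6 can equilibrate) and high dilution against intermolecular aldol; dehydration cannot follow because C1 has no hydrogen.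

Step 18
Reactants: 29; 30 isobutyryl chloride
Product: 31 (3R,3aS,5R,6S,7S,8S,8aR)-7-[(E)-but-2-enoyl]-5,7-bis(TBSO)-3,6-dimethyl-2-oxooctahydro-2H-cyclohepta[b]furan-8-yl 2-methylpropanoate
Conditions: iPrCOCl, pyridine, DMAP (cat.), CH2Cl2, 0 °C → rt
Reagents that add atoms: isobutyryl chloride, CC(C)C(Cl)=O
Why: DMAP-catalysed acylation of the only free hydroxyl; C1–O and C3–O are silylated, so no selectivity problem arises, and the mild base should not trigger retro-aldol cleavage.

Step 19
Reactants: 31
Product: 32 (3R,3aS,5R,6S,7S,8S,8aR)-7-[(E)-but-2-enoyl]-5,7-dihydroxy-3,6-dimethyl-2-oxooctahydro-2H-cyclohepta[b]furan-8-yl 2-methylpropanoate (CNP0268641.1)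
Conditions: HF·pyridine, THF, 0 °C → rt
Reagents that add atoms: none
Why: Fluoride-induced cleavage of both silyl ethers under non-basic conditions, which avoids retro-aldol opening, acyl migration from C7–O to C1–O and conjugate addition to the enone; the silyl ether α to the ketone is activated by the neighbouring carbonyl.

## Compound list

1 | (R)-5-(hydroxymethyl)furan-2(5H)-one | O=C1C=C[C@H](CO)O1 | starting material
2 | (R)-5-(TBSO-methyl)furan-2(5H)-one | O=C1C=C[C@H](CO[Si](C)(C)C(C)(C)C)O1 | intermediate
3 | vinylmagnesium bromide | C=C[Mg]Br | starting material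
4 | (4R,5R)-5-(TBSO-methyl)-2-(trimethylsilyloxy)-4-vinyl-4,5-dihydrofuran (4,5-trans; formed in the flask) | C[Si](C)(C)OC1=C[C@@H](C=C)[C@H](CO[Si](C)(C)C(C)(C)C)O1 | intermediate
5 | (4S,5R)-5-(TBSO-methyl)-4-vinyldihydrofuran-2(3H)-one | O=C1C[C@@H](C=C)[C@H](CO[Si](C)(C)C(C)(C)C)O1 | intermediate
6 | iodomethane | CI | starting material
7 | (3R,4R,5R)-5-(TBSO-methyl)-3-methyl-4-vinyldihydrofuran-2(3H)-one | O=C1[C@H](C)[C@@H](C=C)[C@H](CO[Si](C)(C)C(C)(C)C)O1 | intermediate
8 | (3R,4R,5R)-4-[2-(9-borabicyclo[3.3.1]nonan-9-yl)ethyl]-5-(TBSO-methyl)-3-methyldihydrofuran-2(3H)-one (formed in the flask) | O=C1[C@H](C)[C@@H](CCB2C3CCCC2CCC3)[C@H](CO[Si](C)(C)C(C)(C)C)O1 | intermediate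
9 | (3R,4R,5R)-4-(2-hydroxyethyl)-5-(TBSO-methyl)-3-methyldihydrofuran-2(3H)-one | O=C1[C@H](C)[C@@H](CCO)[C@H](CO[Si](C)(C)C(C)(C)C)O1 | intermediate
10 | (3R,4R,5R)-5-(TBSO-methyl)-3-methyl-4-[2-(TESO)ethyl]dihydrofuran-2(3H)-one | O=C1[C@H](C)[C@@H](CCO[Si](CC)(CC)CC)[C@H](CO[Si](C)(C)C(C)(C)C)O1 | intermediate
11 | (3R,4S,5R)-5-(TBSO-methyl)-3-methyl-3-(phenylselanyl)-4-[2-(TESO)ethyl]dihydrofuran-2(3H)-one (Se trans to the side chain; formed in the flask) | O=C1[C@](C)([Se]c2ccccc2)[C@@H](CCO[Si](CC)(CC)CC)[C@H](CO[Si](C)(C)C(C)(C)C)O1 | intermediate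
12 | (R)-5-(TBSO-methyl)-3-methyl-4-[2-(TESO)ethyl]furan-2(5H)-one | O=C1C(C)=C(CCO[Si](CC)(CC)CC)[C@H](CO[Si](C)(C)C(C)(C)C)O1 | intermediate
13 | (3R,4S,5R)-5-(TBSO-methyl)-3-methyl-4-[2-(TESO)ethyl]dihydrofuran-2(3H)-one (all-cis) | CC[Si](CC)(CC)OCC[C@@H]1[C@@H](OC(=O)[C@@H]1C)CO[Si](C)(C)C(C)(C)C | intermediate
14 | 2-[(2R,3S,4R)-2-(TBSO-methyl)-4-methyl-5-oxooxolan-3-yl]acetaldehyde | O=CC[C@@H]1[C@@H](OC(=O)[C@@H]1C)CO[Si](C)(C)C(C)(C)C | intermediate
15 | cis-2-butene | C/C=C\C | starting material
16 | O-diisopinocampheylboryl derivative of 17 (formed in the flask) | C=C[C@@H](C)[C@H](OB([C@@H]2C[C@@H]3C[C@H]([C@H]2C)C3(C)C)[C@@H]2C[C@@H]3C[C@H]([C@H]2C)C3(C)C)C[C@@H]1[C@@H](OC(=O)[C@@H]1C)CO[Si](C)(C)C(C)(C)C | intermediate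
17 | (3R,4S,5R)-5-(TBSO-methyl)-4-[(2R,3R)-2-hydroxy-3-methylpent-4-en-1-yl]-3-methyldihydrofuran-2(3H)-one | C=C[C@@H](C)[C@H](O)C[C@@H]1[C@@H](OC(=O)[C@@H]1C)CO[Si](C)(C)C(C)(C)C | intermediate
18 | (3R,4S,5R)-5-(TBSO-methyl)-3-methyl-4-[(2R,3S,4R)-2,4,5-trihydroxy-3-methylpentyl]dihydrofuran-2(3H)-one (with its C1 epimer) | OC[C@H](O)[C@@H](C)[C@H](O)C[C@@H]1[C@@H](OC(=O)[C@@H]1C)CO[Si](C)(C)C(C)(C)C | intermediate
19 | (3R,4S,5R)-4-[(2R,3S,4R)-2,4-dihydroxy-3-methyl-5-(TESO)pentyl]-5-(TBSO-methyl)-3-methyldihydrofuran-2(3H)-one (with its C1 epimer; formed in the flask) | CC[Si](CC)(CC)OC[C@H](O)[C@@H](C)[C@H](O)C[C@@H]1[C@@H](OC(=O)[C@@H]1C)CO[Si](C)(C)C(C)(C)C | intermediate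
20 | (3R,4S,5R)-4-[(2R,3S,4R)-2,4-bis(TBSO)-3-methyl-5-(TESO)pentyl]-5-(TBSO-methyl)-3-methyldihydrofuran-2(3H)-one (with its C1 epimer) | CC[Si](CC)(CC)OC[C@H](O[Si](C)(C)C(C)(C)C)[C@@H](C)[C@H](O[Si](C)(C)C(C)(C)C)C[C@@H]1[C@@H](OC(=O)[C@@H]1C)CO[Si](C)(C)C(C)(C)C | intermediate
21 | (2R,3S,4R)-2,4-bis(TBSO)-5-[(2R,3S,4R)-2-(TBSO-methyl)-4-methyl-5-oxooxolan-3-yl]-3-methylpentanal (with its C1 epimer) | O=C[C@H](O[Si](C)(C)C(C)(C)C)[C@@H](C)[C@H](O[Si](C)(C)C(C)(C)C)C[C@@H]1[C@@H](OC(=O)[C@@H]1C)CO[Si](C)(C)C(C)(C)C | intermediate
22 | (E)-1-bromoprop-1-ene | C/C=C/Br | starting material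
23 | (2E,5R,6S,7R)-5,7-bis(TBSO)-6-methyl-8-[(2R,3S,4R)-2-(TBSO-methyl)-4-methyl-5-oxooxolan-3-yl]oct-2-en-4-ol (carbinol CK undefined; with its C1 epimer) | C/C=C/C(O)[C@H](O[Si](C)(C)C(C)(C)C)[C@@H](C)[C@H](O[Si](C)(C)C(C)(C)C)C[C@@H]1[C@@H](OC(=O)[C@@H]1C)CO[Si](C)(C)C(C)(C)C | intermediate
24 | (2E,5R,6S,7R)-5,7-bis(TBSO)-6-methyl-8-[(2R,3S,4R)-2-(TBSO-methyl)-4-methyl-5-oxooxolan-3-yl]oct-2-en-4-one (with its C1 epimer) | C/C=C/C(=O)[C@H](O[Si](C)(C)C(C)(C)C)[C@@H](C)[C@H](O[Si](C)(C)C(C)(C)C)C[C@@H]1[C@@H](OC(=O)[C@@H]1C)CO[Si](C)(C)C(C)(C)C | intermediate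
25 | (2E,5R,6S,7R)-5,7-bis(TBSO)-8-[(2R,3S,4R)-2-(hydroxymethyl)-4-methyl-5-oxooxolan-3-yl]-6-methyloct-2-en-4-one (with its C1 epimer) | C/C=C/C(=O)[C@H](O[Si](C)(C)C(C)(C)C)[C@@H](C)[C@H](O[Si](C)(C)C(C)(C)C)C[C@@H]1[C@@H](OC(=O)[C@@H]1C)CO | intermediate
26 | (2R,3S,4R)-3-[(2R,3S,4R,6E)-2,4-bis(TBSO)-3-methyl-5-oxooct-6-en-1-yl]-4-methyl-5-oxooxolane-2-carbaldehyde (with its C1 epimer) | C/C=C/C(=O)[C@H](O[Si](C)(C)C(C)(C)C)[C@@H](C)[C@H](O[Si](C)(C)C(C)(C)C)C[C@@H]1[C@@H](OC(=O)[C@@H]1C)C=O | intermediate
27 | dibutylboron dienolate of 26 (C1=CK, C2 cis to O–B, silyloxy group cis to the propenyl group; formed in the flask) | C/C=C/C(/OB(CCCC)CCCC)=C(\O[Si](C)(C)C(C)(C)C)[C@@H](C)[C@H](O[Si](C)(C)C(C)(C)C)C[C@@H]1[C@@H](OC(=O)[C@@H]1C)C=O | intermediate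
28 | C7 O-dibutylboryl aldolate of 29 (formed in the flask) | C/C=C/C(=O)[C@]1(O[Si](C)(C)C(C)(C)C)[C@@H](C)[C@H](O[Si](C)(C)C(C)(C)C)C[C@@H]2[C@@H](OC(=O)[C@@H]2C)[C@@H]1OB(CCCC)CCCC | intermediate
29 | (3R,3aS,5R,6S,7S,8S,8aR)-7-[(E)-but-2-enoyl]-5,7-bis(TBSO)-8-hydroxy-3,6-dimethyloctahydro-2H-cyclohepta[b]furan-2-one | C/C=C/C(=O)[C@]1(O[Si](C)(C)C(C)(C)C)[C@@H](C)[C@H](O[Si](C)(C)C(C)(C)C)C[C@@H]2[C@@H](OC(=O)[C@@H]2C)[C@@H]1O | intermediate
30 | isobutyryl chloride | CC(C)C(Cl)=O | starting material
31 | (3R,3aS,5R,6S,7S,8S,8aR)-7-[(E)-but-2-enoyl]-5,7-bis(TBSO)-3,6-dimethyl-2-oxooctahydro-2H-cyclohepta[b]furan-8-yl 2-methylpropanoate | C/C=C/C(=O)[C@]1(O[Si](C)(C)C(C)(C)C)[C@@H](C)[C@H](O[Si](C)(C)C(C)(C)C)C[C@@H]2[C@@H](OC(=O)[C@@H]2C)[C@@H]1OC(=O)C(C)C | intermediate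
32 | (3R,3aS,5R,6S,7S,8S,8aR)-7-[(E)-but-2-enoyl]-5,7-dihydroxy-3,6-dimethyl-2-oxooctahydro-2H-cyclohepta[b]furan-8-yl 2-methylpropanoate | C/C=C/C(=O)[C@]1(O)[C@@H](C)[C@H](O)C[C@@H]2[C@@H](OC(=O)[C@@H]2C)[C@@H]1OC(=O)C(C)C | target

## Step count and least certain steps

Total step count: 19. Longest linear sequence: 19 steps (1 to 32).

Step 17 (key step, new on this substrate class).
- What may go wrong: enolisation at the hindered, fully substituted C1 may be slow, so that γ-deprotonation of the crotonoyl methyl group or enolisation and epimerisation at the aldehyde α-carbon C6 compete. Closure through the other enolate geometry or a boat would give the cis C1–O/C7–O relationship. Intermolecular aldol may intrude.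
- Fallback (known chemistry, enolisation separated from the aldehyde): set out from 25. Acylate the C7 hydroxyl with allyl chloroformate and pyridine to the allyl carbonate F1. Deprotonate the ketone kinetically with LiN(SiMe3)2 at −78 °C in the presence of TBSCl to give the TBS dienol ether F2. Remove the carbonate with Pd(PPh3)4 (zerovalent palladium) and PhSiH3 to give the alcohol F3. Oxidise with pyridine-buffered Dess–Martin periodinane to the aldehyde F4. Close the ring by an intramolecular Mukaiyama aldol with BF3·OEt2 in CH2Cl2 at −78 °C, which rejoins the route at 29. The aldehyde never meets a base, but the open transition state makes the C1/C7 selectivity less predictable.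

Step 6.
- What may go wrong: the selenoxide can eliminate toward the methyl group instead of into the ring, because both syn hydrogens are available.
- Fallback: set out from 10. Accept the exocyclic elimination product, the α-methylene lactone F5, and move the double bond into the ring with RhH(CO)(PPh3)3 in toluene at 80 °C; this rejoins the route at 12.

Step 7.
- What may go wrong: the tetrasubstituted alkene may reduce slowly on the metal surface, and prolonged forcing can cost face selectivity or cleave the allylic ring C–O bond.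
- Fallback: set out from 12 and replace surface hydrogenation by ionic 1,4-reduction with [(Ph3P)CuH]6 and t-BuOH in toluene. Hydride adds to C5 anti to the silyloxymethyl group and the enolate is protonated at C11 from the open face, which rejoins the route at 13 (no new compound, F0).

Step 18.
- What may go wrong: acylation of the C7 hydroxyl next to the quaternary C1 may be sluggish, and longer exposure to amine base invites retro-aldol opening or a 1,2-silyl shift from C1–O to C7–O.
- Fallback: set out from 29 and change from base-mediated to acid-catalysed acyl transfer, isobutyric anhydride with Sc(OTf)3 (cat.) in MeCN at −20 °C; this rejoins the route at 31 (no new compound, F0).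

## Further compounds

F1 | step 17 | C7 O-allyloxycarbonyl derivative of 25 | C/C=C/C(=O)[C@H](O[Si](C)(C)C(C)(C)C)[C@@H](C)[C@H](O[Si](C)(C)C(C)(C)C)C[C@@H]1[C@@H](OC(=O)[C@@H]1C)COC(=O)OCC=C
F2 | step 17 | TBS dienol ether of F1 (C1=CK, geometry undefined) | C/C=C/C(O[Si](C)(C)C(C)(C)C)=C(O[Si](C)(C)C(C)(C)C)[C@@H](C)[C@H](O[Si](C)(C)C(C)(C)C)C[C@@H]1[C@@H](OC(=O)[C@@H]1C)COC(=O)OCC=C
F3 | step 17 | TBS dienol ether with free C7 hydroxyl | C/C=C/C(O[Si](C)(C)C(C)(C)C)=C(O[Si](C)(C)C(C)(C)C)[C@@H](C)[C@H](O[Si](C)(C)C(C)(C)C)C[C@@H]1[C@@H](OC(=O)[C@@H]1C)CO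
F4 | step 17 | TBS dienol ether with C7 aldehyde | C/C=C/C(O[Si](C)(C)C(C)(C)C)=C(O[Si](C)(C)C(C)(C)C)[C@@H](C)[C@H](O[Si](C)(C)C(C)(C)C)C[C@@H]1[C@@H](OC(=O)[C@@H]1C)C=O
F5 | step 6 | (4R,5R)-5-(TBSO-methyl)-3-methylidene-4-[2-(TESO)ethyl]dihydrofuran-2(3H)-one | O=C1C(=C)[C@@H](CCO[Si](CC)(CC)CC)[C@H](CO[Si](C)(C)C(C)(C)C)O1
F0 | step 7 | none | none
F0 | step 18 | none | none
A1 | alternative 1 | open-chain C6 aldehyde with the C1/C7 diol as acetonide, ethynyl on C1, C3 TBS ether and a Z 2-(bromomethyl)enoate terminus | C#C[C@]1(OC(C)(C)O[C@H]1C=O)[C@@H](C)[C@H](O[Si](C)(C)C(C)(C)C)C/C=C(\CBr)C(=O)OC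
A2 | alternative 1 | cis-fused α-methylene lactone on the cycloheptane, C1/C7 diol as acetonide | C#C[C@]1(OC3(C)C)[C@@H](C)[C@H](O[Si](C)(C)C(C)(C)C)C[C@@H]2[C@@H](OC(=O)C2=C)[C@@H]1O3
A3 | alternative 2 | lactone with a Z iodomethylidene group on C5, C7 isobutyrate, C1 TES ether, ketalised methyl ketone and C3 aldehyde | CC1(OCCO1)[C@](O[Si](CC)(CC)CC)([C@@H](C)C=O)[C@@H](OC(=O)C(C)C)[C@@H]2OC(=O)[C@H](C)/C2=C/I
A4 | alternative 2 | bicyclic allylic alcohol with the C4=C5 alkene | CC1(OCCO1)[C@]2(O[Si](CC)(CC)CC)[C@@H](C)[C@H](O)C=C3[C@@H](OC(=O)[C@@H]3C)[C@@H]2OC(=O)C(C)C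
A5 | alternative 3 | all-cis lactone with C3 aldehyde and a Z trisubstituted alkene (C1=C2) next to the C7 isobutyrate | C/C=C(/C)[C@@H](OC(=O)C(C)C)[C@@H]1OC(=O)[C@H](C)[C@@H]1CC=O
A6 | alternative 3 | bicyclic lactone with C3 hydroxyl, C2 methyl and C1 exocyclic methylene | C=C1[C@@H](C)[C@H](O)C[C@@H]2[C@@H](OC(=O)[C@@H]2C)[C@@H]1OC(=O)C(C)C
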